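**Retrosynthetic overview**
- Feature: ring A carries oxygen on all four non-fusion carbons (C5 OMe, C6 OMe, C7 OH, C8 OMe). This C4O4 unit is a squaric diester fused across C4a–C8a of the pyranone ring C; O7, the only free hydroxyl, is carried as a tert-butyl ether and O6 as methyl.
- Key disconnection: C8–C8a, closing ring A by thermal opening of a 4-hydroxy-4-(pyranonyl)cyclobutenone to a vinylketene and six-electron ring closure. The C4a–C5 bond comes before it from a 5-magnesiated 3-methoxy-2-anisyl-4-pyranone and tert-butyl methyl squarate.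
- Ring C: anisyl Grignard plus 3-bromofurfural, Achmatowicz rearrangement, acid-induced loss of HBr to the 3-hydroxy-4-pyranone (the bromine supplies the extra oxidation level), O-methylation, C5 iodination.
- Ring order: the anisyl ring is bought, ring C is made first, ring A last; then O5/O8 methylation and tert-butyl cleavage.

Key step: step 10

Remark: the target has no stereocentre; the stereocentres of the carbinol, the dihydropyranone and the cyclobutenone adduct are all erased later, so these are made as racemates or diastereomer mixtures.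

**Route**

Step 1
Reactants: 1 4-bromoanisole; 2 3-bromofuran-2-carbaldehyde
Product: 4 racemic (3-bromofuran-2-yl)(4-methoxyphenyl)methanol, via 4-methoxyphenylmagnesium bromide 3 (not isolated)
Conditions: 1, Mg, I2 (cat.), THF, reflux; then 2, THF, −20 to 0 °C; then H2O
Reagents that add atoms: none
Why: Grignard formation from the aryl bromide and 1,2-addition to the aldehyde should be far faster than any exchange at the furyl bromide, and the new carbinol centre is formed without control because it is erased in step 3.

Step 2
Reactants: 4 racemic (3-bromofuran-2-yl)(4-methoxyphenyl)methanol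
Product: 5 4-bromo-6-hydroxy-2-(4-methoxyphenyl)-2H-pyran-3(6H)-one (racemic mixture of C2/C6 diastereomers)
Conditions: NBS (1.05 equiv), NaHCO3, THF/H2O (4:1), 0 °C
Reagents that add atoms: water (O)
Why: Achmatowicz rearrangement, in which bromonium attack at the free furan C5, hydration, opening to the Z-enedione and hemiacetal closure through the carbinol oxygen should give the pyranone with the furan C3 bromine at C4, while the buffer protects the acid-labile carbinol and both stereocentres are lost in step 3.

Step 3
Reactants: 5 4-bromo-6-hydroxy-2-(4-methoxyphenyl)-2H-pyran-3(6H)-one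
Product: 6 3-hydroxy-2-(4-methoxyphenyl)-4H-pyran-4-one
Conditions: 1 M aq. H2SO4/1,4-dioxane (1:1), 90 °C
Reagents that add atoms: water (O)
Why: acid-promoted hydrolytic aromatization, the second stage of the halogen route from furfuryl alcohols to maltol-type pyranones, in which ionization of the C6 hemiacetal, addition of water at the bromine-bearing C4, loss of HBr and enolization of C2–H should give the 3-hydroxy-4-pyranone.

Step 4
Reactants: 6 3-hydroxy-2-(4-methoxyphenyl)-4H-pyran-4-one
Product: 7 3-methoxy-2-(4-methoxyphenyl)-4H-pyran-4-one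
Conditions: MeI, K2CO3, acetone, reflux
Reagents that add atoms: iodomethane (CI)
Why: O-alkylation of the acidic enolic hydroxyl (Williamson ether synthesis), as in the methylation of maltol, should be clean because no other acidic site is present.

Step 5
Reactants: 7 3-methoxy-2-(4-methoxyphenyl)-4H-pyran-4-one
Product: 8 5-iodo-3-methoxy-2-(4-methoxyphenyl)-4H-pyran-4-one
Conditions: I2 (0.6 equiv), (NH4)2Ce(NO3)6 (1.1 equiv), MeCN, 60 °C
Reagents that add atoms: iodine (II)
Why: oxidant-assisted electrophilic α-iodination of a vinylogous ester, the reaction type used for C3 of flavones and C5 of uracils, should occur at C5 (the α-carbon of the O1–C6=C5–C4=O unit) faster than on the anisyl ring, which is deactivated by conjugation with the pyranone carbonyl.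

Step 6
Reactants: 9 squaric acid
Product: 10 3,4-dichlorocyclobut-3-ene-1,2-dione
Conditions: (COCl)2 (2.2 equiv), DMF (cat.), 1,2-dichloroethane, 50 °C
Reagents that add atoms: oxalyl chloride (O=C(Cl)C(Cl)=O)
Why: the two vinylogous carboxylic acid hydroxyls should be converted into chlorides by the chloroiminium species formed from DMF and oxalyl chloride (acid chloride formation under Vilsmeier-type catalysis).

Step 7
Reactants: 10 3,4-dichlorocyclobut-3-ene-1,2-dione
Product: 11 3-chloro-4-methoxycyclobut-3-ene-1,2-dione
Conditions: MeOH (1.0 equiv), CH2Cl2, −20 °C to rt, N2 stream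
Reagents that add atoms: methanol (CO)
Why: addition–elimination at the vinylogous acid chloride should stop after one substitution because the new methoxy group donates into the ring and deactivates the remaining C–Cl carbon.

Step 8
Reactants: 11 3-chloro-4-methoxycyclobut-3-ene-1,2-dione
Product: 12 3-tert-butoxy-4-methoxycyclobut-3-ene-1,2-dione
Conditions: KOtBu (1.0 equiv), THF, −78 °C
Reagents that add atoms: potassium tert-butoxide (CC(C)(C)[O-].[K+])
Why: addition–elimination of the alkoxide at the chlorine-bearing carbon should be much faster than displacement of methoxide, and the basic, acid-free medium keeps the tert-butyl ester intact.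

Step 9
Reactants: 8 5-iodo-3-methoxy-2-(4-methoxyphenyl)-4H-pyran-4-one; 12 3-tert-butoxy-4-methoxycyclobut-3-ene-1,2-dione
Product: 14 racemic 2-tert-butoxy-4-hydroxy-3-methoxy-4-[5-methoxy-6-(4-methoxyphenyl)-4-oxo-4H-pyran-3-yl]cyclobut-2-en-1-one, via pyranonylmagnesium chloride 13 (not isolated)
Conditions: 8, iPrMgCl·LiCl (1.05 equiv), THF, −40 °C; then cannulate into 12 (1.2 equiv), THF, −78 to −40 °C; then H2O (pH 7 phosphate buffer)
Reagents that add atoms: none
Why: iodine–magnesium exchange on the electron-poor alkenyl iodide is fast at −40 °C, and the alkenylmagnesium species (kept cold to prevent ring-opening β-elimination) should add 1,2 to the squarate carbonyl beside the methoxy-bearing carbon, because the tert-butoxy group shields the other carbonyl and its oxygen from magnesium coordination (Grignard 1,2-addition to a squaric diester, the carbinol centre forming without control).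

Step 10
Reactants: 14 racemic 2-tert-butoxy-4-hydroxy-3-methoxy-4-[5-methoxy-6-(4-methoxyphenyl)-4-oxo-4H-pyran-3-yl]cyclobut-2-en-1-one
Product: 17 7-tert-butoxy-5,8-dihydroxy-3,6-dimethoxy-2-(4-methoxyphenyl)-4H-chromen-4-one, via vinylketene 15 (not isolated), via 8a-H dienone 16 (not isolated)
Conditions: toluene (0.02 M, degassed), 110 °C, argon
Reagents that add atoms: none
Why: Heating should open the cyclobutenone by conrotatory four-electron ring opening, breaking the bond between the ring carbonyl carbon and the carbinol carbon to give vinylketene 15; the donor hydroxyl is expected to rotate outward, which turns the pyranonyl group inward and places its O–CH=C bond (future C8a=C4a) beside the ketene terminus. A thermally allowed disrotatory six-electron electrocyclization then joins the ketene carbon (future C8) to the pyranone CH next to the ring oxygen (future C8a) and closes ring A as dienone 16, whose C8a–H shifts to oxygen to give the aromatic hydroquinone 17. This is the known thermal ring expansion of 4-alkenyl- and 4-aryl-4-hydroxycyclobutenones to hydroquinones (Moore rearrangement), applied here to a pyranonyl substituent. No stereocentre survives, since the carbinol centre of 14 becomes the sp2 carbon C5 and the transient C8a centre of 16 is lost on tautomerization. The step needs torquoselectivity (hydroxyl out, pyranonyl in), secured by the donor hydroxyl on the breaking bond, and site selectivity, secured because the pyranone C–H carbon is the only terminus that can close a six-membered ring; the O6-methyl/O7-tert-butyl pattern is already fixed in 14. Neutral degassed toluene should leave the tert-butyl ether intact and keep the hydroquinone from air oxidation to the 5,8-quinone.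

Step 11
Reactants: 17 7-tert-butoxy-5,8-dihydroxy-3,6-dimethoxy-2-(4-methoxyphenyl)-4H-chromen-4-one
Product: 18 7-tert-butoxy-3,5,6,8-tetramethoxy-2-(4-methoxyphenyl)-4H-chromen-4-one
Conditions: Me2SO4 (4 equiv), K2CO3, acetone (degassed), reflux, argon
Reagents that add atoms: dimethyl sulfate (COS(=O)(=O)OC)
Why: phenol O-methylation (Williamson type) with excess dimethyl sulfate at reflux should alkylate both the 8-hydroxyl and the chelated 5-hydroxyl, while the tert-butyl ether is inert to base and exclusion of air prevents quinone formation.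

Step 12
Reactants: 18 7-tert-butoxy-3,5,6,8-tetramethoxy-2-(4-methoxyphenyl)-4H-chromen-4-one
Product: 19 7-hydroxy-3,5,6,8-tetramethoxy-2-(4-methoxyphenyl)-4H-chromen-4-one
Conditions: CF3CO2H/CH2Cl2 (1:4), 0 °C to rt
Reagents that add atoms: none
Why: acidolysis of the aryl tert-butyl ether by loss of the tert-butyl cation as isobutene should free only O7, since methyl ethers are stable to trifluoroacetic acid and ring A has no free position for re-alkylation.

**Compound list**

1 | 4-bromoanisole | COc1ccc(Br)cc1 | starting material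
2 | 3-bromofuran-2-carbaldehyde | O=Cc1occc1Br | starting material
3 | 4-methoxyphenylmagnesium bromide | COc1ccc([Mg]Br)cc1 | intermediate (not isolated)
4 | racemic (3-bromofuran-2-yl)(4-methoxyphenyl)methanol | COc1ccc(C(O)c2occc2Br)cc1 | intermediate
5 | 4-bromo-6-hydroxy-2-(4-methoxyphenyl)-2H-pyran-3(6H)-one, racemic mixture of C2/C6 diastereomers | COc1ccc(C2OC(O)C=C(Br)C2=O)cc1 | intermediate
6 | 3-hydroxy-2-(4-methoxyphenyl)-4H-pyran-4-one | COc1ccc(-c2occc(=O)c2O)cc1 | intermediate
7 | 3-methoxy-2-(4-methoxyphenyl)-4H-pyran-4-one | COc1ccc(-c2occc(=O)c2OC)cc1 | intermediate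
8 | 5-iodo-3-methoxy-2-(4-methoxyphenyl)-4H-pyran-4-one | COc1ccc(-c2occ(I)c(=O)c2OC)cc1 | intermediate
9 | squaric acid | OC1=C(O)C(=O)C1=O | starting material
10 | 3,4-dichlorocyclobut-3-ene-1,2-dione | ClC1=C(Cl)C(=O)C1=O | intermediate
11 | 3-chloro-4-methoxycyclobut-3-ene-1,2-dione | COC1=C(Cl)C(=O)C1=O | intermediate
12 | 3-tert-butoxy-4-methoxycyclobut-3-ene-1,2-dione | COC1=C(OC(C)(C)C)C(=O)C1=O | intermediate
13 | [5-methoxy-6-(4-methoxyphenyl)-4-oxo-4H-pyran-3-yl]magnesium chloride (LiCl complex) | COc1ccc(-c2occ([Mg]Cl)c(=O)c2OC)cc1 | intermediate (not isolated)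
14 | racemic 2-tert-butoxy-4-hydroxy-3-methoxy-4-[5-methoxy-6-(4-methoxyphenyl)-4-oxo-4H-pyran-3-yl]cyclobut-2-en-1-one | O=C1C(OC(C)(C)C)=C(OC)C1(O)c1coc(-c2ccc(OC)cc2)c(OC)c1=O | intermediate
15 | (3Z)-2-tert-butoxy-4-hydroxy-3-methoxy-4-[5-methoxy-6-(4-methoxyphenyl)-4-oxo-4H-pyran-3-yl]buta-1,3-dien-1-one | O=C=C(OC(C)(C)C)/C(OC)=C(/O)c1coc(-c2ccc(OC)cc2)c(OC)c1=O | intermediate (not isolated)
16 | racemic 7-tert-butoxy-5-hydroxy-3,6-dimethoxy-2-(4-methoxyphenyl)-4H-chromene-4,8(8aH)-dione | COc1ccc(C2=C(OC)C(=O)C3=C(O)C(OC)=C(OC(C)(C)C)C(=O)C3O2)cc1 | intermediate (not isolated)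
17 | 7-tert-butoxy-5,8-dihydroxy-3,6-dimethoxy-2-(4-methoxyphenyl)-4H-chromen-4-one | COc1ccc(-c2oc3c(O)c(OC(C)(C)C)c(OC)c(O)c3c(=O)c2OC)cc1 | intermediate
18 | 7-tert-butoxy-3,5,6,8-tetramethoxy-2-(4-methoxyphenyl)-4H-chromen-4-one | COc1ccc(-c2oc3c(OC)c(OC(C)(C)C)c(OC)c(OC)c3c(=O)c2OC)cc1 | intermediate
19 | 7-hydroxy-3,5,6,8-tetramethoxy-2-(4-methoxyphenyl)-4H-chromen-4-one | COc1ccc(-c2oc3c(OC)c(O)c(OC)c(OC)c3c(=O)c2OC)cc1 | target

**Step count**

Total steps: 12. Longest linear sequence: 9 steps (steps 1–5 and 9–12); the squarate branch (steps 6–8) joins at step 9.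

**Steps most likely to fail**

Step 9. The Grignard reagent may not discriminate well enough between the two squarate carbonyls. Attack beside the tert-butoxy-bearing carbon would carry the free hydroxyl to C6 instead of C7, and warming of the magnesiated pyranone would open its ring. The fallback removes the regiochemical question with a symmetric squarate and differentiates O6 from O7 late, through the higher acidity of the 7-hydroxyl (para to the C4 carbonyl). It sets out from 10 and from 13 (made from 8 as in step 9) and returns at 19.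
- Compound 10 with benzyl alcohol (2 equiv) and 2,6-lutidine in CH2Cl2 should give 3,4-bis(benzyloxy)cyclobut-3-ene-1,2-dione F1, whose carbonyls are equivalent.
- Addition of 13 at −78 °C should give racemic 2,3-bis(benzyloxy)-4-hydroxy-4-[5-methoxy-6-(4-methoxyphenyl)-4-oxo-4H-pyran-3-yl]cyclobut-2-en-1-one F2.
- Heating in degassed toluene should give 6,7-bis(benzyloxy)-5,8-dihydroxy-3-methoxy-2-(4-methoxyphenyl)-4H-chromen-4-one F3.
- Me2SO4/K2CO3 should give 6,7-bis(benzyloxy)-3,5,8-trimethoxy-2-(4-methoxyphenyl)-4H-chromen-4-one F4.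
- Hydrogenolysis (H2, Pd/C, EtOAc) should give 6,7-dihydroxy-3,5,8-trimethoxy-2-(4-methoxyphenyl)-4H-chromen-4-one F5.
- Benzyl bromide (1 equiv) with KHCO3 in DMF should alkylate the more acidic hydroxyl to give 7-(benzyloxy)-6-hydroxy-3,5,8-trimethoxy-2-(4-methoxyphenyl)-4H-chromen-4-one F6.
- MeI/K2CO3 should give 7-(benzyloxy)-3,5,6,8-tetramethoxy-2-(4-methoxyphenyl)-4H-chromen-4-one F7, and a second hydrogenolysis should give 19.

Step 10. The vinylketene may be diverted: the hydroxyl may rotate inward and lactonize onto the ketene, or the phenolic product may catalyse loss of isobutene. The free hydroquinone may also oxidize during isolation. The fallback runs the ring expansion on the methyl ether of the carbinol, so that O5 arrives already methylated and no hydroquinone is formed. It sets out from 14 and returns at 18.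
- MeI, Ag2O and K2CO3 in MeCN should give racemic 2-tert-butoxy-3,4-dimethoxy-4-[5-methoxy-6-(4-methoxyphenyl)-4-oxo-4H-pyran-3-yl]cyclobut-2-en-1-one F8.
- Heating in degassed toluene should give 7-tert-butoxy-8-hydroxy-3,5,6-trimethoxy-2-(4-methoxyphenyl)-4H-chromen-4-one F9.
- Me2SO4/K2CO3 then methylates the single unchelated phenol to give 18.

Step 5. The iodinating system may attack the anisyl ring ortho to its methoxy group, or conversion at the electron-poor C5 may stall. The fallback makes the target carbon far more nucleophilic by opening the pyranone to an enaminone and then reclosing it with iodine, as in the enaminone route to 3-iodochromones. It sets out from 7 and returns at 8.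
- Pyrrolidine in EtOH should add at the unsubstituted C6 and open the ring to (4E)-2-methoxy-1-(4-methoxyphenyl)-5-(pyrrolidin-1-yl)pent-4-ene-1,3-dione F10 (drawn as the diketone; mainly enolized).
- I2 in CHCl3 should iodinate the enaminone α-carbon, and the enol oxygen should close onto the iminium carbon with loss of pyrrolidine to give 8.

**Further compounds**

F1 | step 9 | 3,4-bis(benzyloxy)cyclobut-3-ene-1,2-dione | O=C1C(=O)C(OCc2ccccc2)=C1OCc1ccccc1
F2 | step 9 | racemic 2,3-bis(benzyloxy)-4-hydroxy-4-[5-methoxy-6-(4-methoxyphenyl)-4-oxo-4H-pyran-3-yl]cyclobut-2-en-1-one | O=C1C(OCc2ccccc2)=C(OCc2ccccc2)C1(O)c1coc(-c2ccc(OC)cc2)c(OC)c1=O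
F3 | step 9 | 6,7-bis(benzyloxy)-5,8-dihydroxy-3-methoxy-2-(4-methoxyphenyl)-4H-chromen-4-one | COc1ccc(-c2oc3c(O)c(OCc4ccccc4)c(OCc4ccccc4)c(O)c3c(=O)c2OC)cc1
F4 | step 9 | 6,7-bis(benzyloxy)-3,5,8-trimethoxy-2-(4-methoxyphenyl)-4H-chromen-4-one | COc1ccc(-c2oc3c(OC)c(OCc4ccccc4)c(OCc4ccccc4)c(OC)c3c(=O)c2OC)cc1
F5 | step 9 | 6,7-dihydroxy-3,5,8-trimethoxy-2-(4-methoxyphenyl)-4H-chromen-4-one | COc1ccc(-c2oc3c(OC)c(O)c(O)c(OC)c3c(=O)c2OC)cc1
F6 | step 9 | 7-(benzyloxy)-6-hydroxy-3,5,8-trimethoxy-2-(4-methoxyphenyl)-4H-chromen-4-one | COc1ccc(-c2oc3c(OC)c(OCc4ccccc4)c(O)c(OC)c3c(=O)c2OC)cc1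
F7 | step 9 | 7-(benzyloxy)-3,5,6,8-tetramethoxy-2-(4-methoxyphenyl)-4H-chromen-4-one | COc1ccc(-c2oc3c(OC)c(OCc4ccccc4)c(OC)c(OC)c3c(=O)c2OC)cc1
F8 | step 10 | racemic 2-tert-butoxy-3,4-dimethoxy-4-[5-methoxy-6-(4-methoxyphenyl)-4-oxo-4H-pyran-3-yl]cyclobut-2-en-1-one | O=C1C(OC(C)(C)C)=C(OC)C1(OC)c1coc(-c2ccc(OC)cc2)c(OC)c1=O
F9 | step 10 | 7-tert-butoxy-8-hydroxy-3,5,6-trimethoxy-2-(4-methoxyphenyl)-4H-chromen-4-one | COc1ccc(-c2oc3c(O)c(OC(C)(C)C)c(OC)c(OC)c3c(=O)c2OC)cc1
F10 | step 5 | (4E)-2-methoxy-1-(4-methoxyphenyl)-5-(pyrrolidin-1-yl)pent-4-ene-1,3-dione | COc1ccc(C(=O)C(OC)C(=O)/C=C/N2CCCC2)cc1
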